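**Strategy**

The trans-decalin is disconnected through ring B at C5–C10 and C7–C8. These bonds flank C6, so a temporary C6 ketone lets one carbonyl act twice: a cationic gold catalyst adds the C5 enol across the C10=C20 alkene (closing ring A and making the angular methyl) and then the C7 enol to the C8≡C17 alkyne (closing ring B and leaving the exocyclic methylene). The step exploits the C20 methyl on quaternary C10 and the C8=C17 methylene beside C7 of ring B. Its precursor is an acyclic methyl ketone carrying the C3, C4 and C9 stereocentres, a 1,1-disubstituted alkene and a terminal alkyne; afterwards C6 is deoxygenated and the hydroxylactone is added by aldol.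

Key step: step 11

Numbering: atoms carry labdane numbers (C1–C10 decalin, C11–C16 side chain and lactone, C17 exocyclic methylene, C18 and C19 on C4, C20 on C10).

Assumption: compounds 10, 20 and 22 are taken as commercial, and the sense of induction of the BINAP ligands in steps 2 and 8 is assigned by analogy with simple β-keto esters and enoates (the antipodal ligand would be used if the sense proves opposite).

**Route**

Step 1
Reactants: 1 methyl acetoacetate; 2 2,3-dibromopropene
Product: 3 methyl 6-bromo-3-oxohept-6-enoate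
Conditions: NaH, then n-BuLi, THF, 0 °C; 2, 0 °C → rt; aq. HCl quench
Reagents that add atoms: none
Why: γ-Alkylation of the β-keto ester dianion: the more reactive terminal carbanion displaces the allylic bromide of 2 by SN2, the vinylic bromide being inert.

Step 2
Reactants: 3 methyl 6-bromo-3-oxohept-6-enoate
Product: 4 methyl (3R)-6-bromo-3-hydroxyhept-6-enoate
Conditions: H2 (4 atm), RuCl2[(R)-BINAP] (0.5 mol%), MeOH, 60 °C
Reagents that add atoms: none
Why: Noyori asymmetric hydrogenation of a β-keto ester: the ester-chelated ruthenium hydride with (R)-BINAP should deliver hydride to one carbonyl face and set C3 as R, and the bromoalkene should not be reduced.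

Step 3
Reactants: 4 methyl (3R)-6-bromo-3-hydroxyhept-6-enoate
Product: 5 methyl (2R,3R)-2-allyl-6-bromo-3-hydroxyhept-6-enoate
Conditions: LDA (2.2 equiv), THF, −78 → −20 °C; allyl bromide, DMPU, −78 → −20 °C; aq. HCl quench
Reagents that add atoms: allyl bromide, C=CCBr
Why: Fráter–Seebach alkylation: the lithium-chelated alkoxide enolate is allylated on the face away from the C3 chain, which should give the anti (2R,3R) product.

Step 4
Reactants: 5 methyl (2R,3R)-2-allyl-6-bromo-3-hydroxyhept-6-enoate
Product: 6 methyl (2S,3R)-2-allyl-6-bromo-3-hydroxy-2-methylhept-6-enoate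
Conditions: LDA (2.5 equiv), THF/DMPU, −78 → −20 °C; MeI, −78 → −10 °C; aq. HCl quench
Reagents that add atoms: iodomethane, CI
Why: Second Fráter–Seebach alkylation: the chelated dianion is again attacked anti to the alkoxide side, so methyl enters where allyl had entered and the quaternary C4 centre is set as 2S (methyl anti, allyl syn to the oxygen).

Step 5
Reactants: 6 methyl (2S,3R)-2-allyl-6-bromo-3-hydroxy-2-methylhept-6-enoate
Product: 7 TBS ether of 6
Conditions: TBSOTf, 2,6-lutidine, CH2Cl2, 0 °C
Reagents that add atoms: tert-butyldimethylsilyl trifluoromethanesulfonate, CC(C)(C)[Si](C)(C)OS(=O)(=O)C(F)(F)F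
Why: Silylation of the hindered secondary alcohol with the silyl triflate; it prevents lactol formation with the later ketone and retro-aldol cleavage.

Step 6
Reactants: 7 TBS ether of 6
Product: 8 methyl ketone (C6 ketone, acetonyl group on C4)
Conditions: PdCl2 (10 mol%), CuCl, O2 (1 atm), DMF/H2O (7:1), rt
Reagents that add atoms: water, O
Why: Wacker–Tsuji oxidation: Markovnikov hydroxypalladation of the monosubstituted allyl alkene gives the methyl ketone, the 1,1-disubstituted bromoalkene being unreactive.

Step 7
Reactants: 8 methyl ketone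
Product: 9 alkenyl pinacol boronate
Conditions: B2pin2, PdCl2(dppf) (3 mol%), KOAc, dioxane, 80 °C
Reagents that add atoms: bis(pinacolato)diboron, CC1(C)OB(OC1(C)C)B1OC(C)(C)C(C)(C)O1
Why: Miyaura borylation: oxidative addition of zerovalent palladium into the alkenyl bromide and transmetalation with the diboron give the 1,1-disubstituted alkenyl boronate, the weak acetate base leaving ketone and esters untouched.

Step 8
Reactants: 9 alkenyl pinacol boronate; 10 methyl (2E)-4,4-dimethoxybut-2-enoate
Product: 11 dimethyl (2S,3R,7S)-3-(TBS-oxy)-7-(dimethoxymethyl)-2-methyl-6-methylidene-2-(2-oxopropyl)nonanedioate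
Conditions: [Rh(cod)Cl]2 (3 mol%), (R)-BINAP (7 mol%), K3PO4, dioxane/H2O (10:1), 80 °C
Reagents that add atoms: none
Why: Hayashi–Miyaura reaction (rhodium-catalysed asymmetric conjugate addition): the alkenylrhodium species adds to the β-carbon of the enoate and the chiral bisphosphine selects the enoate face, setting C9 (S here) independently of the remote C3 and C4 centres.

Step 9
Reactants: 11 acetal diester
Product: 12 dimethyl (2S,3R,7S)-3-(TBS-oxy)-7-formyl-2-methyl-6-methylidene-2-(2-oxopropyl)nonanedioate
Conditions: Amberlyst-15, acetone/H2O (20:1), 0 °C → rt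
Reagents that add atoms: water, O
Why: Mild acid-catalysed acetal hydrolysis unmasks the C8 aldehyde without touching the silyl ether; the α-branched aldehyde is used at once.

Step 10
Reactants: 12 aldehyde
Product: 13 dimethyl (2S,3R,7S)-3-(TBS-oxy)-7-ethynyl-2-methyl-6-methylidene-2-(2-oxopropyl)nonanedioate
Conditions: dimethyl (1-diazo-2-oxopropyl)phosphonate, K2CO3, MeOH, 0 °C
Reagents that add atoms: dimethyl (1-diazo-2-oxopropyl)phosphonate, CC(=O)C(=[N+]=[N-])P(=O)(OC)OC
Why: Ohira–Bestmann (Seyferth–Gilbert) homologation: the diazophosphonate anion adds to the aldehyde and not to the methyl ketone, and the alkylidene carbene rearranges to the terminal alkyne (C17), low temperature limiting epimerisation at C9.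

Step 11
Reactants: 13 acyclic keto enyne
Product: 15 trans-decalin keto diester, via ring-A ketone 14 (not isolated)
Conditions: (IPr)AuCl (10 mol%; IPr = 1,3-bis(2,6-diisopropylphenyl)imidazol-2-ylidene), AgNTf2 (10 mol%), 4 Å MS, toluene, 90 °C
Reagents that add atoms: none
Why: Proposed new method: the cationic gold centre coordinates the C10=C20 alkene and the C5 enol of the C6 ketone attacks the more substituted carbon C10 (6-exo-trig, Markovnikov), protodeauration turning C20 into the angular methyl; the regenerated ketone then enolises towards C7 and that enol attacks the gold-activated C8≡C17 alkyne at C8 (6-exo-dig), protodeauration leaving the exocyclic methylene. The closest known reaction types are the gold-catalysed intramolecular hydroalkylation of unactivated alkenes by simple ketones and the gold-catalysed Conia-ene carbocyclisation of ketone enol equivalents onto alkynes; using both in tandem on the α and α′ carbons of one ketone is the new element. Ring A must close first because every other enol–π pairing would give an eight- or ten-membered ring, and ring B can then close only through C7 because C5 would give a four-membered ring. C10 is set in a chair transition state with the C3 silyloxy group and the C9 side chain equatorial and the smaller C4 ester axial beside the incoming C20, and C5 stays enolisable, so it settles under thermodynamic control with the acyl carbon equatorial and the ring fusion trans. The step needs the alkyne to survive until ring A exists and the β,γ-unsaturated ketone to survive afterwards; the methyl ester at C12 (no irreversible oxygen cyclisation onto the alkyne), the bulky silyl ether at C3, the exclusion of water and the absence of base are meant to secure this.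

Step 12
Reactants: 15 trans-decalin keto diester
Product: 17 deoxygenated decalin diester, via tosylhydrazone 16 (not isolated)
Conditions: TsNHNH2, MeOH/THF, 45 °C; then catecholborane, CHCl3, 0 °C; NaOAc·3H2O, reflux
Reagents that add atoms: none
Why: Caglioti-type reduction in the catecholborane (Kabalka) variant: hydride addition to the tosylhydrazone, loss of sulfinate and loss of N2 from the diazene replace the C6 carbonyl by CH2 under near-neutral conditions that should leave the exocyclic alkene in place.

Step 13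
Reactants: 17 deoxygenated decalin diester
Product: 18 12,19-diol
Conditions: LiAlH4, THF, 0 °C → rt; aq. NaOH work-up
Reagents that add atoms: none
Why: Hydride reduction of both methyl esters; LiAlH4 is needed for the hindered axial C19 ester and leaves the alkene and the silyl ether.

Step 14
Reactants: 18 12,19-diol
Product: 19 19-hydroxy-12-aldehyde
Conditions: TEMPO (10 mol%), PhI(OAc)2, CH2Cl2, rt
Reagents that add atoms: none
Why: Oxoammonium (TEMPO) oxidation: the unhindered C12 primary alcohol should be oxidised to the aldehyde much faster than the neopentyl axial C19 alcohol.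

Step 15
Reactants: 20 methyl [(4S)-2,2-dimethyl-1,3-dioxolan-4-yl]acetate
Product: 21 [(4S)-2,2-dimethyl-1,3-dioxolan-4-yl]acetic acid
Conditions: LiOH, THF/H2O, 0 °C → rt; then 1 M HCl to pH 4, 0 °C
Reagents that add atoms: lithium hydroxide, [Li+].[OH-]
Why: Saponification of the methyl ester; careful acidification keeps the acetonide.

Step 16
Reactants: 21 acetonide acid; 22 (4R)-4-benzyl-1,3-oxazolidin-2-one
Product: 24 N-acyl oxazolidinone, via mixed pivalic anhydride 23 (not isolated)
Conditions: PivCl, Et3N, THF, −20 °C; then 22, LiCl, −20 °C → rt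
Reagents that add atoms: none
Why: N-Acylation of the oxazolidinone through the mixed anhydride, the hindered pivaloyl carbonyl directing attack to the desired acyl group.

Step 17
Reactants: 19 19-hydroxy-12-aldehyde; 24 N-acyl oxazolidinone
Product: 26 syn-aldol adduct, via C19 dibutylborinate 25 (not isolated)
Conditions: 24, Bu2BOTf, Et3N, CH2Cl2, −78 → 0 °C; 19 premixed with Bu2BOTf/Et3N at −78 °C, added at −78 → 0 °C; then pH 7 buffer, MeOH, H2O2, 0 °C
Reagents that add atoms: none
Why: Evans syn aldol: the Z-boron enolate reacts through a chair Zimmerman–Traxler transition state on the face opposite the benzyl group of the (R)-auxiliary, which should set C12 (S) and C13 (S), while the C19 hydroxyl is masked in the flask as its borinate.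

Step 18
Reactants: 26 syn-aldol adduct
Product: 28 CNP0113086.2, via deprotected imide 27 (not isolated)
Conditions: 48% aq. HF, MeCN/H2O, 0 °C → rt
Reagents that add atoms: none
Why: Acidic global deprotection and lactonisation: HF cleaves the silyl ether and hydrolyses the terminal acetonide, and the freed primary C15 hydroxyl closes the γ-lactone on the imide carbonyl (5-exo-trig acyl substitution) with loss of the auxiliary, no stereocentre being touched.

**Compound list**

1 | methyl 3-oxobutanoate (methyl acetoacetate) | CC(=O)CC(=O)OC | starting material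
2 | 2,3-dibromoprop-1-ene | C=C(Br)CBr | starting material
3 | methyl 6-bromo-3-oxohept-6-enoate | COC(=O)CC(=O)CCC(Br)=C | intermediate
4 | methyl (3R)-6-bromo-3-hydroxyhept-6-enoate | COC(=O)C[C@H](O)CCC(Br)=C | intermediate
5 | methyl (2R,3R)-6-bromo-3-hydroxy-2-(prop-2-en-1-yl)hept-6-enoate (anti) | C=CC[C@@H](C(=O)OC)[C@H](O)CCC(Br)=C | intermediate
6 | methyl (2S,3R)-6-bromo-3-hydroxy-2-methyl-2-(prop-2-en-1-yl)hept-6-enoate | C=CC[C@](C)(C(=O)OC)[C@H](O)CCC(Br)=C | intermediate
7 | methyl (2S,3R)-6-bromo-3-[(tert-butyldimethylsilyl)oxy]-2-methyl-2-(prop-2-en-1-yl)hept-6-enoate | C=CC[C@](C)(C(=O)OC)[C@H](O[Si](C)(C)C(C)(C)C)CCC(Br)=C | intermediate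
8 | methyl (2S,3R)-6-bromo-3-[(tert-butyldimethylsilyl)oxy]-2-methyl-2-(2-oxopropyl)hept-6-enoate | CC(=O)C[C@](C)(C(=O)OC)[C@H](O[Si](C)(C)C(C)(C)C)CCC(Br)=C | intermediate
9 | methyl (2S,3R)-3-[(tert-butyldimethylsilyl)oxy]-2-methyl-2-(2-oxopropyl)-6-(4,4,5,5-tetramethyl-1,3,2-dioxaborolan-2-yl)hept-6-enoate | CC(=O)C[C@](C)(C(=O)OC)[C@H](O[Si](C)(C)C(C)(C)C)CCC(=C)B1OC(C)(C)C(C)(C)O1 | intermediate
10 | methyl (2E)-4,4-dimethoxybut-2-enoate | COC(=O)/C=C/C(OC)OC | starting material
11 | dimethyl (2S,3R,7S)-3-[(tert-butyldimethylsilyl)oxy]-7-(dimethoxymethyl)-2-methyl-6-methylidene-2-(2-oxopropyl)nonanedioate | CC(=O)C[C@](C)(C(=O)OC)[C@H](O[Si](C)(C)C(C)(C)C)CCC(=C)[C@@H](C(OC)OC)CC(=O)OC | intermediate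
12 | dimethyl (2S,3R,7S)-3-[(tert-butyldimethylsilyl)oxy]-7-formyl-2-methyl-6-methylidene-2-(2-oxopropyl)nonanedioate | CC(=O)C[C@](C)(C(=O)OC)[C@H](O[Si](C)(C)C(C)(C)C)CCC(=C)[C@@H](C=O)CC(=O)OC | intermediate
13 | dimethyl (2S,3R,7S)-3-[(tert-butyldimethylsilyl)oxy]-7-ethynyl-2-methyl-6-methylidene-2-(2-oxopropyl)nonanedioate | CC(=O)C[C@](C)(C(=O)OC)[C@H](O[Si](C)(C)C(C)(C)C)CCC(=C)[C@@H](C#C)CC(=O)OC | intermediate
14 | ring-A ketone: dimethyl (3R,4S,5S,9R,10S)-3-[(tert-butyldimethylsilyl)oxy]-6-oxo-7,8-seco-13,14,15,16-tetranorlabd-8(17)-yne-12,19-dioate | CC(=O)[C@@H]1[C@](C)(C(=O)OC)[C@H](O[Si](C)(C)C(C)(C)C)CC[C@@]1(C)[C@@H](C#C)CC(=O)OC | intermediate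
15 | dimethyl (3R,4S,5S,9R,10S)-3-[(tert-butyldimethylsilyl)oxy]-6-oxo-13,14,15,16-tetranorlabd-8(17)-ene-12,19-dioate | C=C1CC(=O)[C@@H]2[C@](C)(C(=O)OC)[C@H](O[Si](C)(C)C(C)(C)C)CC[C@@]2(C)[C@@H]1CC(=O)OC | intermediate
16 | C6 (4-methylbenzenesulfonyl)hydrazone of 15 | C=C1CC(=NNS(=O)(=O)c3ccc(C)cc3)[C@@H]2[C@](C)(C(=O)OC)[C@H](O[Si](C)(C)C(C)(C)C)CC[C@@]2(C)[C@@H]1CC(=O)OC | intermediate
17 | dimethyl (3R,4S,5S,9R,10S)-3-[(tert-butyldimethylsilyl)oxy]-13,14,15,16-tetranorlabd-8(17)-ene-12,19-dioate | C=C1CC[C@@H]2[C@](C)(C(=O)OC)[C@H](O[Si](C)(C)C(C)(C)C)CC[C@@]2(C)[C@@H]1CC(=O)OC | intermediate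
18 | (3R,4R,5S,9R,10S)-3-[(tert-butyldimethylsilyl)oxy]-13,14,15,16-tetranorlabd-8(17)-ene-12,19-diol | C=C1CC[C@@H]2[C@](C)(CO)[C@H](O[Si](C)(C)C(C)(C)C)CC[C@@]2(C)[C@@H]1CCO | intermediate
19 | (3R,4R,5S,9R,10S)-3-[(tert-butyldimethylsilyl)oxy]-19-hydroxy-13,14,15,16-tetranorlabd-8(17)-en-12-al | C=C1CC[C@@H]2[C@](C)(CO)[C@H](O[Si](C)(C)C(C)(C)C)CC[C@@]2(C)[C@@H]1CC=O | intermediate
20 | methyl [(4S)-2,2-dimethyl-1,3-dioxolan-4-yl]acetate | COC(=O)C[C@H]1COC(C)(C)O1 | starting material
21 | [(4S)-2,2-dimethyl-1,3-dioxolan-4-yl]acetic acid | OC(=O)C[C@H]1COC(C)(C)O1 | intermediate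
22 | (4R)-4-benzyl-1,3-oxazolidin-2-one | O=C1N[C@H](Cc2ccccc2)CO1 | starting material
23 | [(4S)-2,2-dimethyl-1,3-dioxolan-4-yl]acetic pivalic anhydride | CC(C)(C)C(=O)OC(=O)C[C@H]1COC(C)(C)O1 | intermediate
24 | (4R)-4-benzyl-3-{[(4S)-2,2-dimethyl-1,3-dioxolan-4-yl]acetyl}-1,3-oxazolidin-2-one | O=C(C[C@H]1COC(C)(C)O1)N1[C@H](Cc2ccccc2)COC1=O | intermediate
25 | 19-O-dibutylboryl derivative of 19 | C=C1CC[C@@H]2[C@](C)(COB(CCCC)CCCC)[C@H](O[Si](C)(C)C(C)(C)C)CC[C@@]2(C)[C@@H]1CC=O | intermediate
26 | (4R)-4-benzyl-3-[(2S,3S)-2-[(4S)-2,2-dimethyl-1,3-dioxolan-4-yl]-3-hydroxy-4-(decalin unit of 19)butanoyl]-1,3-oxazolidin-2-one (12S,13S,14S) | C=C1CC[C@@H]2[C@](C)(CO)[C@H](O[Si](C)(C)C(C)(C)C)CC[C@@]2(C)[C@@H]1C[C@H](O)[C@@H]([C@H]1COC(C)(C)O1)C(=O)N1[C@H](Cc2ccccc2)COC1=O | intermediate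
27 | deprotected imide (3,12,14,15,19-pentaol) | C=C1CC[C@@H]2[C@](C)(CO)[C@H](O)CC[C@@]2(C)[C@@H]1C[C@H](O)[C@@H]([C@H](O)CO)C(=O)N1[C@H](Cc2ccccc2)COC1=O | intermediate
28 | CNP0113086.2: (3S,4S)-4-hydroxy-3-{(1S)-1-hydroxy-2-[(1R,4aS,5R,6R,8aS)-6-hydroxy-5-(hydroxymethyl)-5,8a-dimethyl-2-methylidenedecahydronaphthalen-1-yl]ethyl}oxolan-2-one | C=C1CC[C@@H]2[C@](C)(CO)[C@H](O)CC[C@@]2(C)[C@@H]1C[C@H](O)[C@@H]1C(=O)OC[C@H]1O | target

**Step count and risks**

Total step count: 18. Longest linear sequence: 16 (steps 1–14, 17 and 18); steps 15 and 16 make the aldol partner.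

Most likely to fail, first: step 11. The alkyne may be consumed (hydration, oligomerisation) before ring A has formed, the bond between the two hindered carbons C5 and C10 may not form, the face selectivity at C10 may be poor, or the exocyclic alkene may move into conjugation with the ketone. The fallback makes the two bonds one after the other with known chemistry and sets out from acetal 11, which has no alkyne. Gold-catalysed ketone–alkene hydroalkylation ((IPr)AuCl/AgClO4, toluene, 90 °C; a thermal Conia-ene cyclisation in a sealed tube is the alternative) should give ring-A keto acetal F1. Acetal hydrolysis gives ring-A keto aldehyde F2, whose C9 is no longer allylic, and Ohira–Bestmann homologation gives monocycle 14, now isolated. TBSOTf/Et3N then gives the kinetic silyl enol ether F3 on the methyl side, and Ph3PAuCl/AgBF4 in CH2Cl2/MeOH closes ring B by the established silyl enol ether–alkyne 6-exo-dig carbocyclisation, coming back to the route at decalin 15.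

Second: step 10. Under the basic homologation the aldehyde may lose its configuration at C9 or its alkene may move into conjugation. The fallback sets out from aldehyde 12 and avoids base while the carbonyl is present. Corey–Fuchs olefination under neutral conditions (CBr4, PPh3, Zn, CH2Cl2, 0 °C) gives 1,1-dibromoalkene F4. Palladium-catalysed hydrogenolysis (Bu3SnH, Pd(PPh3)4) removes the bromine trans to the chain and gives (Z)-bromoalkene F5. Fluoride-induced anti-elimination (TBAF·3H2O, DMF) then returns to alkyne 13, the C3 silyl ether being re-installed with TBSOTf should it be lost.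

Third: step 8. Transmetalation of the hindered 1,1-disubstituted alkenyl boronate may be slower than protodeboronation, and face discrimination on the acyclic enoate may be poor. The fallback sets out from boronate 9 and replaces catalyst control by an auxiliary on a cyclic, more reactive acceptor. Rhodium-catalysed addition without chiral ligand ([Rh(cod)OH]2, dioxane/H2O) to (5R)-5-[(1R,2S,5R)-menthyloxy]furan-2(5H)-one should place the alkenyl group trans to the acetal substituent and give menthyloxy lactone F6. Acid-catalysed methanolysis (camphorsulfonic acid, MeOH, HC(OMe)3) opens the acyl acetal to methyl ester and dimethyl acetal and comes back to the route at 11.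

Further compounds
F1 | step 11 | ring-A keto acetal (C5–C10 bond formed, C8 as dimethyl acetal) | CC(=O)[C@@H]1[C@](C)(C(=O)OC)[C@H](O[Si](C)(C)C(C)(C)C)CC[C@@]1(C)[C@@H](C(OC)OC)CC(=O)OC
F2 | step 11 | ring-A keto aldehyde | CC(=O)[C@@H]1[C@](C)(C(=O)OC)[C@H](O[Si](C)(C)C(C)(C)C)CC[C@@]1(C)[C@@H](C=O)CC(=O)OC
F3 | step 11 | kinetic tert-butyldimethylsilyl enol ether of 14 (C6=C7) | C=C(O[Si](C)(C)C(C)(C)C)[C@@H]1[C@](C)(C(=O)OC)[C@H](O[Si](C)(C)C(C)(C)C)CC[C@@]1(C)[C@@H](C#C)CC(=O)OC
F4 | step 10 | 1,1-dibromoalkene from 12 | CC(=O)C[C@](C)(C(=O)OC)[C@H](O[Si](C)(C)C(C)(C)C)CCC(=C)[C@@H](C=C(Br)Br)CC(=O)OC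
F5 | step 10 | (Z)-bromoalkene | CC(=O)C[C@](C)(C(=O)OC)[C@H](O[Si](C)(C)C(C)(C)C)CCC(=C)[C@@H](/C=C\Br)CC(=O)OC
F6 | step 8 | trans-4-alkenyl-5-(menthyloxy)butyrolactone | CC(=O)C[C@](C)(C(=O)OC)[C@H](O[Si](C)(C)C(C)(C)C)CCC(=C)[C@@H]1CC(=O)O[C@H]1O[C@@H]1C[C@H](C)CC[C@H]1C(C)C
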